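Start with the two settings you can turn, then carry one number from the earlier runs to the new flask.

| setting | alpha | theta | flask |
|---|---|---|---|
| substrate | 1 M | 2.2 M | 1.5 M |
| remark | run made earlier | run made earlier |  |
| time |  |  | 50 h |

| alpha: time / h | alpha: target / % | theta: time / h | theta: target / % |
|---|---|---|---|
| 0.333 | 17.5 | 0.333 | 9.3 |
| 1.00 | 19.4 | 1.00 | 10.3 |
| 3.00 | 15.4 | 3.00 | 8.8 |
| 10.0 | 7.2 | 10.0 | 6.0 |
| 30.0 | 1.6 | 30.0 | 0.6 |

(readings scatter by 1 percentage point)

- percentages count the substrate that a species holds: one self-condensation product counts as two
- target is meant together with its crystals
- solid, in amounts per volume of the solution: crystals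
- on the list of suspects stand: substrate <-> target; substrate <-> isomer of the product; target <-> isomer of the product; crystals <-> target; target -> over-reaction product; 2 substrate -> self-condensation product

- time up to 50 h at which target stands highest
- the amount of target, in percent of the substrate charged, at that time

1. Time. By hand, target builds up and then leaks away, so more time need not help. In both earlier runs the highest reading stands at 1.00 h: 19.4 % in alpha, 10.3 % in theta. At 30.0 h they have sunk to 1.6 % and 0.6 %. Look for the new flask's best near 1.00 h, far inside 50 h.

2. Charge. By hand, if the steps go as written, substrate makes target at a rate that follows its amount, while self-condensation follows the square of that amount. Divide the second rate by the first and time drops out: this ratio, a selectivity factor, grows with the substrate present. The runs agree: the highest reading of theta, charged 2.20 times as heavily as alpha, is lower by a factor of 1.88.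

3. The number to carry. Divide the logarithm of that second factor by the logarithm of the first: 0.803. This is the charge exponent, the power of the charge by which the highest reading falls between these two runs. My reckoning from the alpha reading for 1.5 M gives 14.0 %, with each reading scattering by 1 percentage point.

4. The forecast says 14.2 % at 0.8 h, citing “second-order self-condensation wasting more substrate at high loading”.

5. The flask gives 14.1 % at 0.728 h, and the forecast holds.

    substrate ⇌ target (K = 7.40, k = 0.0270 /min)
    substrate ⇌ isomer of the product (K = 2.60, k = 0.00150 /min)
    target ⇌ isomer of the product (k = 0.0130 /min)
    crystals ⇌ target, rate k4*(cs4 - [target]) while solid is left; crystals form when [target] > cs4 (solubility = 0.960 M, k = 0.310 /min)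
    target → over-reaction product (k = 0.00170 /min)
    2 substrate → self-condensation product (k = 0.0990 /M/min)

At the start of this flask, self-condensation uses substrate 11 times as fast as the forward step to target, and at 0.728 h self-condensation product holds 76.9 % of the charge against 14.1 % in target. With the charge exponent 0.803, the alpha reading gives 14.0 % for this flask against its 14.1 %, and for the neighbour flask charged with 0.90 M it gives 21.1 %, where that flask stands at 19.0 %, a gap of 2.1 points.

(The runs were computed for an exercise.)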